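The bicyclo[3.3.1]nonane is cut in ring B (C1, C8, C7, C6, C5, C9) at C5–C6 and at the C7–prenyl bond. The key step uses two features: C5 is the enol carbon of the ring A trione, and C6=C7 can be a vinyl group on the quaternary C8 next to C1. Divalent palladium lets C5 add to C6, and the C7–Pd bond left behind is exchanged for prenyl by a tertiary allylic chloride, so one operation closes ring B and sets C5 and C7. The precursor is a dearomatised acylphloroglucinol whose C1/C8 pair comes from a Claisen rearrangement of a neryl ether; it is resolved before the key step.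

Key step: step 7

Remark: locants C1–C9 are those of the bicyclo[3.3.1]nonane throughout, enolised triones are drawn as one tautomer, and a racemate is written as both enantiomers joined by a dot.

Step 1
Reactants: 1 phloroglucinol; 2 3-hydroxybenzoic acid
Product: 3 (3-hydroxyphenyl)(2,4,6-trihydroxyphenyl)methanone
Conditions: ZnCl2, POCl3, 70 °C; then ice/H2O
Reagents that add atoms: 3-hydroxybenzoic acid (2), O=C(O)c1cccc(O)c1
Why: Friedel–Crafts acylation by the acid activated with POCl3/ZnCl2, in which the three equivalent ring positions of phloroglucinol allow only one monoketone, the new aryl ketone deactivates the ring towards a second acylation and the meta-hydroxy acid cannot close a xanthone.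

Step 2
Reactants: 3 (3-hydroxyphenyl)(2,4,6-trihydroxyphenyl)methanone; 4 prenyl bromide
Product: 5 (3-hydroxyphenyl)[2,4,6-trihydroxy-3,5-bis(3-methylbut-2-en-1-yl)phenyl]methanone
Conditions: 4 (2.1 equiv), 10% aq KOH (2.2 equiv), 0 °C; then 1 M HCl
Reagents that add atoms: prenyl bromide (4), CC(C)=CCBr
Why: Twofold C-alkylation of the phloroglucinolate in water, the standard entry to diprenylated acylphloroglucinols, which can only occur at the two free ring positions, with the base limited to what the liberated HBr consumes so that the less acidic benzoyl phenol stays mostly protonated and is not O-alkylated.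

Step 3
Reactants: 5 (3-hydroxyphenyl)[2,4,6-trihydroxy-3,5-bis(3-methylbut-2-en-1-yl)phenyl]methanone; 6 tert-butyldimethylsilyl chloride
Product: 7 {3-[(tert-butyldimethylsilyl)oxy]phenyl}[2,4,6-trihydroxy-3,5-bis(3-methylbut-2-en-1-yl)phenyl]methanone
Conditions: 6 (1.05 equiv), imidazole, DMF, −20 → 0 °C
Reagents that add atoms: tert-butyldimethylsilyl chloride (6), CC(C)(C)[Si](C)(C)Cl
Why: Silyl ether formation under steric control, since the benzoyl-ring hydroxyl is the only one without ortho substituents and without a hydrogen bond to the ketone, while each of the three ring hydroxyls is flanked by two substituents and would give a far more labile silyl ether that should not survive aqueous work-up.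

Step 4
Reactants: 7 {3-[(tert-butyldimethylsilyl)oxy]phenyl}[2,4,6-trihydroxy-3,5-bis(3-methylbut-2-en-1-yl)phenyl]methanone; 8 nerol
Product: 9 {3-[(tert-butyldimethylsilyl)oxy]phenyl}{4-[(2Z)-3,7-dimethylocta-2,6-dien-1-yl]oxy-2,6-dihydroxy-3,5-bis(3-methylbut-2-en-1-yl)phenyl}methanone
Conditions: 8 (1.1 equiv), PPh3, DIAD, THF, 0 °C → rt
Reagents that add atoms: nerol (8), CC(C)=CCC/C(C)=C\CO
Why: Mitsunobu etherification, in which the betaine deprotonates the most acidic, non-chelated hydroxyl (para to the aroyl group) and its phenoxide displaces the oxyphosphonium of the primary allylic alcohol by SN2 with the Z double bond intact; the minor ortho ether is removed at this stage because its rearrangement would lead to the C8 epimer.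

Step 5
Reactants: 9 neryl ether of step 4
Product: 10 racemic (6S*)-2-{3-[(tert-butyldimethylsilyl)oxy]benzoyl}-6-[(3S*)-3,7-dimethylocta-1,6-dien-3-yl]-3,5-dihydroxy-4,6-bis(3-methylbut-2-en-1-yl)cyclohexa-2,4-dien-1-one
Conditions: Eu(fod)3 (10 mol %; fod = 6,6,7,7,8,8,8-heptafluoro-2,2-dimethyloctane-3,5-dionate), NaHCO3, CHCl3, 45 °C
Reagents that add atoms: none
Why: Lewis-acid-assisted aromatic Claisen rearrangement (concerted [3,3]) onto an ortho carbon that already bears prenyl, so that the product cannot re-aromatise and rests as the enolised trione, with the chair transition state and the Z alkene (homoprenyl chain pseudo-axial, methyl pseudo-equatorial) fixing the relative configuration of the two new quaternary centres C1 and C8, and with the two mirror-image approaches equally populated so that the racemate results.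

Step 6
Reactants: 10 racemic dearomatised trione of step 5
Product: 11 (6S)-2-{3-[(tert-butyldimethylsilyl)oxy]benzoyl}-6-[(3S)-3,7-dimethylocta-1,6-dien-3-yl]-3,5-dihydroxy-4,6-bis(3-methylbut-2-en-1-yl)cyclohexa-2,4-dien-1-one
Conditions: preparative SFC on amylose tris(3,5-dimethylphenylcarbamate), CO2/MeOH (0.1% HCO2H), 25 °C
Reagents that add atoms: none
Why: Chromatographic resolution of the racemate on a chiral stationary phase, which needs no reaction at the sensitive polyene trione and is aided by the acidic modifier that keeps the vinylogous acid protonated, the (6S,3′S) enantiomer being identified by circular dichroism or by X-ray analysis of a heavy-atom salt.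

Step 7
Reactants: 11 resolved dearomatised trione (ring carbon 6 = C1, side-chain carbon 3 = C8, vinyl = C7=C6); 12 3-chloro-3-methylbut-1-ene
Product: 15 (1S,5S,7R,8S)-3-{3-[(tert-butyldimethylsilyl)oxy]benzoyl}-4-hydroxy-8-methyl-1,5,7-tris(3-methylbut-2-en-1-yl)-8-(4-methylpent-3-en-1-yl)bicyclo[3.3.1]non-3-ene-2,9-dione, via C7 alkylpalladium chloride 13 (not isolated), via allylic chloride insertion adduct 14 (not isolated)
Conditions: PdCl2(MeCN)2 (15 mol %), LiCl (1 equiv), NaHCO3 (2 equiv), 12 (10 equiv), THF, 25 °C
Reagents that add atoms: 3-chloro-3-methylbut-1-ene (12), C=CC(C)(C)Cl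
Why: Proposed new method: PdCl2(MeCN)2 binds the only monosubstituted alkene (C6=C7), the enol carbon C5 attacks C6 from the face opposite to the metal (outer-sphere anti carbopalladation, the proton going to NaHCO3) to give the σ-alkyl species 13, and 13 inserts the terminal alkene of 12 with palladium on the internal carbon (14), so that β-chloride elimination releases the prenyl group and returns divalent palladium without an external oxidant. The closest known reaction types are the divalent-palladium-catalysed 6-endo additions of β-diketone enols to pendant terminal alkenes and the interception of alkylpalladium species from heteroatom nucleopalladation by allyl chloride (insertion, then β-halide elimination); joining the two with a carbon nucleophile and a tertiary allylic chloride is new. Ring B closes 6-endo-trig with the C9 carbonyl inside the new ring, which is preferred over 5-exo attack at the neopentyl C7 and over closure through C3, whose nucleophilicity is lowered by the chelated aroyl group. C5 can only bond on the face of ring A that carries the C8 chain, so its configuration follows from C1; in the chair-like closure the C7–Pd bond is antiperiplanar to the new C5–C6 bond and therefore equatorial (exo), and insertion and elimination replace it with retention, which gives 7R with methyl axial and homoprenyl equatorial at C8. The step needs C-attack in preference to O-attack (the oxygens on C2 and C9 could close five-membered rings at C7) and capture of 13 before β-hydride loss towards C6: the first rests on the diketone precedent and on the perpendicular approach of the tethered alkene to the C5 π-face, the second on the absence of β-hydrogen at C8, on chloride slowing β-hydride elimination and on the excess of 12.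

Step 8
Reactants: 15 aryl silyl ether of the target
Product: 16 (1S,5S,7R,8S)-4-hydroxy-3-(3-hydroxybenzoyl)-8-methyl-1,5,7-tris(3-methylbut-2-en-1-yl)-8-(4-methylpent-3-en-1-yl)bicyclo[3.3.1]non-3-ene-2,9-dione (CNP0406274.2)
Conditions: TBAF, AcOH (1:1), THF, 0 °C
Reagents that add atoms: none
Why: Fluoride-induced cleavage of the aryl silyl ether, driven by Si–F bond formation and buffered with acetic acid so that the enolised trione, the four trisubstituted alkenes and the four stereocentres are not touched.

Compound list
1 | phloroglucinol | Oc1cc(O)cc(O)c1 | starting material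
2 | 3-hydroxybenzoic acid | O=C(O)c1cccc(O)c1 | starting material
3 | (3-hydroxyphenyl)(2,4,6-trihydroxyphenyl)methanone | O=C(c1cccc(O)c1)c1c(O)cc(O)cc1O | intermediate
4 | prenyl bromide (1-bromo-3-methylbut-2-ene) | CC(C)=CCBr | starting material
5 | (3-hydroxyphenyl)[2,4,6-trihydroxy-3,5-bis(3-methylbut-2-en-1-yl)phenyl]methanone | O=C(c1cccc(O)c1)c1c(O)c(CC=C(C)C)c(O)c(CC=C(C)C)c1O | intermediate
6 | tert-butyldimethylsilyl chloride | CC(C)(C)[Si](C)(C)Cl | starting material
7 | {3-[(tert-butyldimethylsilyl)oxy]phenyl}[2,4,6-trihydroxy-3,5-bis(3-methylbut-2-en-1-yl)phenyl]methanone | CC(C)(C)[Si](C)(C)Oc1cccc(c1)C(=O)c1c(O)c(CC=C(C)C)c(O)c(CC=C(C)C)c1O | intermediate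
8 | nerol | CC(C)=CCC/C(C)=C\CO | starting material
9 | {3-[(tert-butyldimethylsilyl)oxy]phenyl}{4-[(2Z)-3,7-dimethylocta-2,6-dien-1-yl]oxy-2,6-dihydroxy-3,5-bis(3-methylbut-2-en-1-yl)phenyl}methanone | CC(C)(C)[Si](C)(C)Oc1cccc(c1)C(=O)c1c(O)c(CC=C(C)C)c(OC/C=C(/C)CCC=C(C)C)c(CC=C(C)C)c1O | intermediate
10 | racemic (6S*)-2-{3-[(tert-butyldimethylsilyl)oxy]benzoyl}-6-[(3S*)-3,7-dimethylocta-1,6-dien-3-yl]-3,5-dihydroxy-4,6-bis(3-methylbut-2-en-1-yl)cyclohexa-2,4-dien-1-one | CC(C)=CCC[C@@](C)(C=C)[C@]1(CC=C(C)C)C(=O)C(C(=O)c2cccc(O[Si](C)(C)C(C)(C)C)c2)=C(O)C(CC=C(C)C)=C1O.CC(C)=CCC[C@](C)(C=C)[C@@]1(CC=C(C)C)C(=O)C(C(=O)c2cccc(O[Si](C)(C)C(C)(C)C)c2)=C(O)C(CC=C(C)C)=C1O | intermediate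
11 | (6S)-2-{3-[(tert-butyldimethylsilyl)oxy]benzoyl}-6-[(3S)-3,7-dimethylocta-1,6-dien-3-yl]-3,5-dihydroxy-4,6-bis(3-methylbut-2-en-1-yl)cyclohexa-2,4-dien-1-one | CC(C)=CCC[C@@](C)(C=C)[C@]1(CC=C(C)C)C(=O)C(C(=O)c2cccc(O[Si](C)(C)C(C)(C)C)c2)=C(O)C(CC=C(C)C)=C1O | intermediate
12 | 3-chloro-3-methylbut-1-ene | C=CC(C)(C)Cl | starting material
13 | C7 alkylpalladium chloride of the closed bicycle (palladium exo at C7, other ligands on palladium omitted) | CC(C)=CCC[C@@]1(C)[C@H]([Pd]Cl)C[C@]2(CC=C(C)C)C(=O)[C@@]1(CC=C(C)C)C(=O)C(C(=O)c1cccc(O[Si](C)(C)C(C)(C)C)c1)=C2O | intermediate (not isolated)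
14 | insertion adduct of 13 and 12, C7–CH2–CH(PdCl)–C(CH3)2Cl (configuration at the palladium-bearing carbon open, other ligands omitted) | CC(C)=CCC[C@@]1(C)[C@H](CC([Pd]Cl)C(C)(C)Cl)C[C@]2(CC=C(C)C)C(=O)[C@@]1(CC=C(C)C)C(=O)C(C(=O)c1cccc(O[Si](C)(C)C(C)(C)C)c1)=C2O | intermediate (not isolated)
15 | (1S,5S,7R,8S)-3-{3-[(tert-butyldimethylsilyl)oxy]benzoyl}-4-hydroxy-8-methyl-1,5,7-tris(3-methylbut-2-en-1-yl)-8-(4-methylpent-3-en-1-yl)bicyclo[3.3.1]non-3-ene-2,9-dione | CC(C)=CCC[C@@]1(C)[C@H](CC=C(C)C)C[C@]2(CC=C(C)C)C(=O)[C@@]1(CC=C(C)C)C(=O)C(C(=O)c1cccc(O[Si](C)(C)C(C)(C)C)c1)=C2O | intermediate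
16 | (1S,5S,7R,8S)-4-hydroxy-3-(3-hydroxybenzoyl)-8-methyl-1,5,7-tris(3-methylbut-2-en-1-yl)-8-(4-methylpent-3-en-1-yl)bicyclo[3.3.1]non-3-ene-2,9-dione | CC(C)=CCC[C@@]1(C)[C@H](CC=C(C)C)C[C@]2(CC=C(C)C)C(=O)[C@@]1(CC=C(C)C)C(=O)C(C(=O)c1cccc(O)c1)=C2O | target

Total step count: 8 (seven reactions and one resolution). Longest linear sequence: 8 steps (1 → 16).

Steps most likely to fail

1. Step 7. Processes at risk:
- β-hydride loss from the C7 alkylpalladium 13 towards C6 before the hindered chloride 12 inserts;
- ring closure through an enol oxygen on C2 or C9 at C7 in place of C5 at C6;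
- direct prenylation of the enolate by ionised 12.

The fallback uses known chemistry, gives up the vinyl precursor, sets out from 7 and returns at 15. It is the established alkylative dearomatisation–annulation of diprenylated acylphloroglucinols with an α-(acetoxymethyl) enal, followed by Wittig homologation of the resulting C7 aldehyde. The enal is made from 6-methylhept-5-en-2-one: Knoevenagel condensation with diethyl malonate (TiCl4, pyridine) gives diethyl 2-(6-methylhept-5-en-2-ylidene)malonate F1, i-Bu2AlH gives the diol F2, one equivalent of Ac2O the monoacetate F3, and MnO2 the enal F4. Alkene geometry in F3 and F4 is immaterial because C8 becomes tetrahedral. The dianion of 7 (LiN(SiMe3)2, THF, 0 → 60 °C) and F4 undergo conjugate addition, loss of acetate and a second conjugate addition. This joins C5–C6 and C1–C8 through the two prenyl-bearing ring carbons and leaves the bicyclic C7 aldehyde F5, whose exo aldehyde is reached by enolisation. C8 is not controlled in this sequence and the product is racemic, so the isomer shown has to be separated from its C8 epimer and the enantiomers separated on the chiral phase of step 6. Ph3P=CHOMe converts F5 into the enol ether F6, dilute aqueous acid gives the homologated aldehyde F7, and Ph3P=C(CH3)2 turns F7 into 15.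

2. Step 5. Processes at risk, at the temperature the para ether needs:
- ionisation of the neryl group, which loses the concerted pathway and the link between Z geometry, chair and configuration;
- a following Cope shift of the strained C1–C8 bond, which would move the side chain to C5 as a linear neryl group;
- a boat transition state, which would give the C8 epimer.

The fallback sets out from 5 and returns at 10. The allyl group is moved to the oxygen next to the aroyl group, where ether oxygen and ketone can hold one Lewis acid in a six-membered chelate, so that the rearrangement should run at or below room temperature. Silylation of 5 with 2.2 equiv of 6 caps the two reactive hydroxyls (benzoyl phenol and the acidic para hydroxyl) to give the bis-silyl ether F8. Mitsunobu reaction of one of its two equivalent ortho hydroxyls with geraniol gives the geranyl ether F9. The E alcohol is required here: the ether carbon now becomes C2 and not C9, so the chair transition state needs the opposite alkene geometry to reach the same C1/C8 relationship. Cu(OTf)2 (10 mol %), CH2Cl2, 0 °C gives the silyl dienol ether F10 as the racemate, and aqueous citric acid cleaves its vinylogous silyl ester, not the aryl silyl ether, to give 10.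

3. Step 2. Processes at risk: over-alkylation to dearomatised gem-diprenyl products, O-alkylation of the benzoyl phenol and incomplete second prenylation.

The fallback sets out from 3 and returns at 5 without any new compound (F0). It is electrophilic prenylation of the neutral phloroglucinol ring with 2-methylbut-3-en-2-ol and BF3·OEt2 in dioxane at room temperature. This Friedel–Crafts alkylation by the dimethylallyl cation needs no phenoxide and leaves the deactivated benzoyl ring alone. Closure of the product to chromans is its known side reaction and is limited by short contact time.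

Further compounds
F1 | step 7 | diethyl 2-(6-methylhept-5-en-2-ylidene)propanedioate | CCOC(=O)C(C(=O)OCC)=C(C)CCC=C(C)C
F2 | step 7 | 2-(6-methylhept-5-en-2-ylidene)propane-1,3-diol | OCC(CO)=C(C)CCC=C(C)C
F3 | step 7 | 2-(hydroxymethyl)-3,7-dimethylocta-2,6-dien-1-yl acetate (E/Z mixture) | CC(=O)OCC(CO)=C(C)CCC=C(C)C
F4 | step 7 | 2-formyl-3,7-dimethylocta-2,6-dien-1-yl acetate (E/Z mixture) | CC(=O)OCC(C=O)=C(C)CCC=C(C)C
F5 | step 7 | C7 carbaldehyde analogue of 15 (exo formyl in place of the C7 prenyl group; isomer shown after separation) | CC(C)=CCC[C@@]1(C)[C@H](C=O)C[C@]2(CC=C(C)C)C(=O)[C@@]1(CC=C(C)C)C(=O)C(C(=O)c1cccc(O[Si](C)(C)C(C)(C)C)c1)=C2O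
F6 | step 7 | C7 2-methoxyethenyl analogue of 15 (E/Z mixture) | CC(C)=CCC[C@@]1(C)[C@H](C=COC)C[C@]2(CC=C(C)C)C(=O)[C@@]1(CC=C(C)C)C(=O)C(C(=O)c1cccc(O[Si](C)(C)C(C)(C)C)c1)=C2O
F7 | step 7 | C7 2-oxoethyl analogue of 15 | CC(C)=CCC[C@@]1(C)[C@H](CC=O)C[C@]2(CC=C(C)C)C(=O)[C@@]1(CC=C(C)C)C(=O)C(C(=O)c1cccc(O[Si](C)(C)C(C)(C)C)c1)=C2O
F8 | step 5 | {3-[(tert-butyldimethylsilyl)oxy]phenyl}{4-[(tert-butyldimethylsilyl)oxy]-2,6-dihydroxy-3,5-bis(3-methylbut-2-en-1-yl)phenyl}methanone | CC(C)(C)[Si](C)(C)Oc1cccc(c1)C(=O)c1c(O)c(CC=C(C)C)c(O[Si](C)(C)C(C)(C)C)c(CC=C(C)C)c1O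
F9 | step 5 | {3-[(tert-butyldimethylsilyl)oxy]phenyl}{4-[(tert-butyldimethylsilyl)oxy]-2-[(2E)-3,7-dimethylocta-2,6-dien-1-yl]oxy-6-hydroxy-3,5-bis(3-methylbut-2-en-1-yl)phenyl}methanone | CC(C)(C)[Si](C)(C)Oc1cccc(c1)C(=O)c1c(O)c(CC=C(C)C)c(O[Si](C)(C)C(C)(C)C)c(CC=C(C)C)c1OC/C=C(\C)CCC=C(C)C
F10 | step 5 | racemic C9 O-tert-butyldimethylsilyl dienol ether of 10 | CC(C)=CCC[C@@](C)(C=C)[C@]1(CC=C(C)C)C(=O)C(C(=O)c2cccc(O[Si](C)(C)C(C)(C)C)c2)=C(O)C(CC=C(C)C)=C1O[Si](C)(C)C(C)(C)C.CC(C)=CCC[C@](C)(C=C)[C@@]1(CC=C(C)C)C(=O)C(C(=O)c2cccc(O[Si](C)(C)C(C)(C)C)c2)=C(O)C(CC=C(C)C)=C1O[Si](C)(C)C(C)(C)C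
F0 | step 2 | none | none
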